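**Plan**

- Retrosynthesis: after removal of three allyl ethers and one silyl ether, ring C is cut at C4–C4a (cycloacylation of a (Z)-3-aryl-3-aryloxyacrylic acid), then at O1–C2 (phenoxide addition to an arylpropiolate), then at C3–C4 and C2–C1' (carboxylation and Sonogashira coupling on ring B), and last at the benzylic C–C bond of the side chain (glycidate opening), the isopropenyl group being traced to the glycidate ester.
- Forward: ring B receives the side chain and then the alkynoate, ring A is attached through oxygen, and ring C, the only ring that is built, closes last by C–C bond formation.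
- Enabling feature: C4a of ring A is ortho to the C5 and C8a oxygens and para to the C7 oxygen, so it is a strongly nucleophilic arene carbon; the two carbons ortho to the vinyl ether oxygen of the 3,5-dioxygenated phenoxy ring are equivalent, so only one flavone can form.
- Stereochemistry: the single (R) centre comes from methyl (R)-glycidate; its C–O bond is never broken, and the descriptor stays R because oxygen > carboxyl-derived carbon > benzylic carbon holds in every intermediate.

Key step: step 12

**Route**

Step 1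
Reactants: 1 4-bromo-2-iodophenol; 2 allyl bromide
Product: 3 1-(allyloxy)-4-bromo-2-iodobenzene
Conditions: K2CO3, acetone, reflux
Reagents that add atoms: none
Why: Williamson ether synthesis, the phenoxide displacing bromide from the allylic halide while both aryl halides are inert to carbonate.

Step 2
Reactants: 3 1-(allyloxy)-4-bromo-2-iodobenzene; 4 methyl (R)-glycidate
Product: 6 methyl (2R)-3-[2-(allyloxy)-5-bromophenyl]-2-hydroxypropanoate, via arylmagnesium chloride 5 (not isolated)
Conditions: i-PrMgCl·LiCl, THF, −20 °C; then CuI (10 mol%), 4, −40 → −20 °C; aq NH4Cl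
Reagents that add atoms: none
Why: Iodine–magnesium exchange is much faster at the iodide ortho to the alkoxy group than at the bromide, and under copper catalysis the aryl Grignard reagent opens the epoxide by SN2 attack at the unsubstituted C3 in preference to the ester carbonyl (copper-catalysed Grignard–epoxide coupling), so the C2 centre is carried over untouched as R.

Step 3
Reactants: 6 methyl (2R)-3-[2-(allyloxy)-5-bromophenyl]-2-hydroxypropanoate
Product: 7 methyl (2R)-3-[2-(allyloxy)-5-bromophenyl]-2-[(tert-butyldimethylsilyl)oxy]propanoate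
Conditions: TBSCl, imidazole, DMF, rt
Reagents that add atoms: tert-butyldimethylsilyl chloride, CC(C)(C)[Si](C)(C)Cl
Why: Imidazole-promoted silylation of a secondary alcohol, which masks the hydroxyl before the organometallic and acylation steps.

Step 4
Reactants: 7 methyl (2R)-3-[2-(allyloxy)-5-bromophenyl]-2-[(tert-butyldimethylsilyl)oxy]propanoate
Product: 9 (3R)-4-[2-(allyloxy)-5-bromophenyl]-3-[(tert-butyldimethylsilyl)oxy]butan-2-one, via Weinreb amide 8 (not isolated)
Conditions: MeNH(OMe)·HCl, i-PrMgCl, THF, −20 °C; then MeMgBr, −20 → 0 °C; aq NH4Cl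
Reagents that add atoms: methylmagnesium bromide, C[Mg]Br
Why: One-pot Weinreb ketone synthesis, in which the chloromagnesium amide converts the ester into amide 8 and the chelated adduct of 8 with MeMgBr persists until work-up, so that the methyl ketone should form without over-addition, without enolisation of the α-silyloxy centre and without exchange at the aryl bromide.

Step 5
Reactants: 9 (3R)-4-[2-(allyloxy)-5-bromophenyl]-3-[(tert-butyldimethylsilyl)oxy]butan-2-one
Product: 10 {[(2R)-1-[2-(allyloxy)-5-bromophenyl]-3-methylbut-3-en-2-yl]oxy}(tert-butyl)dimethylsilane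
Conditions: Ph3PCH3Br, KN(SiMe3)2, THF, 0 °C; then 9, −78 → 0 °C
Reagents that add atoms: methyltriphenylphosphonium bromide, C[P+](c1ccccc1)(c1ccccc1)c1ccccc1.[Br-]
Why: Wittig methylenation of a methyl ketone with the non-stabilised ylide is fast at low temperature, which should outrun enolisation of the α-silyloxy ketone and keep the R centre intact.

Step 6
Reactants: 10 {[(2R)-1-[2-(allyloxy)-5-bromophenyl]-3-methylbut-3-en-2-yl]oxy}(tert-butyl)dimethylsilane; 11 trimethylsilylacetylene
Product: 12 {[4-(allyloxy)-3-[(2R)-2-[(tert-butyldimethylsilyl)oxy]-3-methylbut-3-en-1-yl]phenyl]ethynyl}trimethylsilane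
Conditions: PdCl2(PhCN)2 (3 mol%), [(t-Bu)3PH]BF4 (6 mol%), CuI (2 mol%), (i-Pr)2NH, dioxane, rt
Reagents that add atoms: none
Why: Sonogashira coupling at the aryl bromide, where the electron-rich phosphine lets zerovalent palladium insert at room temperature, a temperature at which, with a hindered amine as base, the aryl allyl ether should not be ionised and the 1,1-disubstituted alkene is no competent Heck partner.

Step 7
Reactants: 12 {[4-(allyloxy)-3-[(2R)-2-[(tert-butyldimethylsilyl)oxy]-3-methylbut-3-en-1-yl]phenyl]ethynyl}trimethylsilane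
Product: 13 {[(2R)-1-[2-(allyloxy)-5-ethynylphenyl]-3-methylbut-3-en-2-yl]oxy}(tert-butyl)dimethylsilane
Conditions: K2CO3 (cat.), MeOH/THF, rt
Reagents that add atoms: none
Why: Methoxide-catalysed protiodesilylation of the alkynylsilane, to which the secondary alkyl silyl ether is stable.

Step 8
Reactants: 13 {[(2R)-1-[2-(allyloxy)-5-ethynylphenyl]-3-methylbut-3-en-2-yl]oxy}(tert-butyl)dimethylsilane
Product: 15 methyl 3-{4-(allyloxy)-3-[(2R)-2-[(tert-butyldimethylsilyl)oxy]-3-methylbut-3-en-1-yl]phenyl}prop-2-ynoate, via lithium acetylide 14 (not isolated)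
Conditions: n-BuLi, THF, −78 °C; then ClCO2Me, −78 → 0 °C
Reagents that add atoms: methyl chloroformate, COC(=O)Cl
Why: Deprotonation of the terminal alkyne, the most acidic site, followed by C-acylation of the acetylide with the chloroformate (acetylide carboxylation) gives the alkynoate that carries C2, C3 and C4 of the flavone.

Step 9
Reactants: 16 phloroglucinol; 2 allyl bromide
Product: 17 3,5-bis(allyloxy)phenol
Conditions: allyl bromide (2.0 equiv), K2CO3, DMF, rt
Reagents that add atoms: allyl bromide (second equivalent), C=CCBr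
Why: Twofold Williamson etherification, each of two phenoxide oxygens displacing bromide from one molecule of allyl bromide, the bis-ether being separated by chromatography from mono- and tri-ether, which is acceptable for a single step on inexpensive material.

Step 10
Reactants: 15 methyl 3-{4-(allyloxy)-3-[(2R)-2-[(tert-butyldimethylsilyl)oxy]-3-methylbut-3-en-1-yl]phenyl}prop-2-ynoate; 17 3,5-bis(allyloxy)phenol
Product: 18 methyl (2Z)-3-{4-(allyloxy)-3-[(2R)-2-[(tert-butyldimethylsilyl)oxy]-3-methylbut-3-en-1-yl]phenyl}-3-[3,5-bis(allyloxy)phenoxy]prop-2-enoate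
Conditions: Cs2CO3 (0.3 equiv), DMF, 60 °C
Reagents that add atoms: none
Why: Base-catalysed oxa-Michael addition of the phenoxide to the β-carbon of the alkynoate with anti protonation places the aryloxy group cis to the ester (Z), O-attack being expected for a caesium phenoxide in DMF, and any E isomer can be carried on because step 12 can equilibrate it.

Step 11
Reactants: 18 methyl (2Z)-3-{4-(allyloxy)-3-[(2R)-2-[(tert-butyldimethylsilyl)oxy]-3-methylbut-3-en-1-yl]phenyl}-3-[3,5-bis(allyloxy)phenoxy]prop-2-enoate
Product: 19 (2Z)-3-{4-(allyloxy)-3-[(2R)-2-[(tert-butyldimethylsilyl)oxy]-3-methylbut-3-en-1-yl]phenyl}-3-[3,5-bis(allyloxy)phenoxy]prop-2-enoic acid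
Conditions: LiOH, THF/MeOH/H2O, rt; then 1 M HCl to pH 4, 0 °C
Reagents that add atoms: lithium hydroxide, [Li+].[OH-]
Why: Saponification at the acyl carbon, the doubly substituted β-carbon being shielded from hydroxide, with silyl and allyl ethers stable to LiOH and to the brief cold acidification.

Step 12
Reactants: 19 (2Z)-3-{4-(allyloxy)-3-[(2R)-2-[(tert-butyldimethylsilyl)oxy]-3-methylbut-3-en-1-yl]phenyl}-3-[3,5-bis(allyloxy)phenoxy]prop-2-enoic acid
Product: 21 5,7-bis(allyloxy)-2-{4-(allyloxy)-3-[(2R)-2-[(tert-butyldimethylsilyl)oxy]-3-methylbut-3-en-1-yl]phenyl}-4H-chromen-4-one, via acid chloride 20 (not isolated)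
Conditions: 1-chloro-N,N,2-trimethylprop-1-en-1-amine, CH2Cl2, 0 °C → rt; then ZnCl2 (1.0 M in Et2O), 2,6-di-tert-butyl-4-methylpyridine, 0 °C → rt
Reagents that add atoms: none
Why: The chloroenamine converts the acid into acid chloride 20 without releasing HCl, and ZnCl2 then polarises the C–Cl bond to an acylium-like carbon, stabilised by the β-aryloxy oxygen and held over an ortho carbon of ring A; attack there forms C4–C4a and loss of the proton to the hindered pyridine restores the arene (intramolecular Friedel–Crafts acylation). The closest known reaction is the classical cycloacylation of 3-aryloxycinnamic acids or their chlorides to flavones, run here with a weak Lewis acid and a proton trap in place of strong acid. Ring C closes as a six-membered ring by 6-exo attack of the arene carbon on the acyl carbon, the carbonyl oxygen staying outside the ring. No stereocentre is formed and the silyloxy-bearing carbon is not involved. The step needs attack on ring A rather than on ring B (indenone formation) or on another molecule: the Z geometry holds the acyl group next to the aryloxy ring, the attacked carbon is ortho to the C8a and C5 oxygens and para to the C7 oxygen, both ortho carbons are equivalent, and any E isomer can equilibrate through the oxocarbenium form of the acylium ion. Because O1–C2 already exists no aurone can arise, and the buffered medium should spare the silyl ether, the allyl ethers and the 1,1-disubstituted alkene.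

Step 13
Reactants: 21 5,7-bis(allyloxy)-2-{4-(allyloxy)-3-[(2R)-2-[(tert-butyldimethylsilyl)oxy]-3-methylbut-3-en-1-yl]phenyl}-4H-chromen-4-one
Product: 22 2-{3-[(2R)-2-[(tert-butyldimethylsilyl)oxy]-3-methylbut-3-en-1-yl]-4-hydroxyphenyl}-5,7-dihydroxy-4H-chromen-4-one
Conditions: Pd(PPh3)4 (5 mol%), morpholine, THF, rt
Reagents that add atoms: none
Why: Tsuji–Trost deallylation, in which zerovalent palladium ionises each aryl allyl ether to a π-allyl complex and a phenoxide and morpholine traps the allyl group, while the silyl-protected allylic alcohol is no leaving group under these conditions.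

Step 14
Reactants: 22 2-{3-[(2R)-2-[(tert-butyldimethylsilyl)oxy]-3-methylbut-3-en-1-yl]-4-hydroxyphenyl}-5,7-dihydroxy-4H-chromen-4-one
Product: 23 5,7-dihydroxy-2-{4-hydroxy-3-[(2R)-2-hydroxy-3-methylbut-3-en-1-yl]phenyl}-4H-chromen-4-one
Conditions: Bu4NF, AcOH (1:1), THF, rt
Reagents that add atoms: none
Why: Fluoride cleavage of the Si–O bond, buffered with acetic acid so that no medium acidic enough to add the ortho phenol to the 1,1-disubstituted alkene arises, and the C–O bond of the stereocentre is not touched.

**Compound list**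

1 | 4-bromo-2-iodophenol | Oc1ccc(Br)cc1I | starting material
2 | allyl bromide | C=CCBr | starting material
3 | 1-(allyloxy)-4-bromo-2-iodobenzene | C=CCOc1ccc(Br)cc1I | intermediate
4 | methyl (R)-glycidate | COC(=O)[C@H]1CO1 | starting material
5 | [2-(allyloxy)-5-bromophenyl]magnesium chloride | C=CCOc1ccc(Br)cc1[Mg]Cl | intermediate
6 | methyl (2R)-3-[2-(allyloxy)-5-bromophenyl]-2-hydroxypropanoate | COC(=O)[C@H](O)Cc1cc(Br)ccc1OCC=C | intermediate
7 | methyl (2R)-3-[2-(allyloxy)-5-bromophenyl]-2-[(tert-butyldimethylsilyl)oxy]propanoate | COC(=O)[C@H](O[Si](C)(C)C(C)(C)C)Cc1cc(Br)ccc1OCC=C | intermediate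
8 | (2R)-3-[2-(allyloxy)-5-bromophenyl]-2-[(tert-butyldimethylsilyl)oxy]-N-methoxy-N-methylpropanamide | CON(C)C(=O)[C@H](O[Si](C)(C)C(C)(C)C)Cc1cc(Br)ccc1OCC=C | intermediate
9 | (3R)-4-[2-(allyloxy)-5-bromophenyl]-3-[(tert-butyldimethylsilyl)oxy]butan-2-one | CC(=O)[C@H](O[Si](C)(C)C(C)(C)C)Cc1cc(Br)ccc1OCC=C | intermediate
10 | {[(2R)-1-[2-(allyloxy)-5-bromophenyl]-3-methylbut-3-en-2-yl]oxy}(tert-butyl)dimethylsilane | C=C(C)[C@H](O[Si](C)(C)C(C)(C)C)Cc1cc(Br)ccc1OCC=C | intermediate
11 | trimethylsilylacetylene | C#C[Si](C)(C)C | starting material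
12 | {[4-(allyloxy)-3-[(2R)-2-[(tert-butyldimethylsilyl)oxy]-3-methylbut-3-en-1-yl]phenyl]ethynyl}trimethylsilane | C=C(C)[C@H](O[Si](C)(C)C(C)(C)C)Cc1cc(C#C[Si](C)(C)C)ccc1OCC=C | intermediate
13 | {[(2R)-1-[2-(allyloxy)-5-ethynylphenyl]-3-methylbut-3-en-2-yl]oxy}(tert-butyl)dimethylsilane | C=C(C)[C@H](O[Si](C)(C)C(C)(C)C)Cc1cc(C#C)ccc1OCC=C | intermediate
14 | lithium acetylide of 13 | C=C(C)[C@H](O[Si](C)(C)C(C)(C)C)Cc1cc(C#C[Li])ccc1OCC=C | intermediate
15 | methyl 3-{4-(allyloxy)-3-[(2R)-2-[(tert-butyldimethylsilyl)oxy]-3-methylbut-3-en-1-yl]phenyl}prop-2-ynoate | C=C(C)[C@H](O[Si](C)(C)C(C)(C)C)Cc1cc(C#CC(=O)OC)ccc1OCC=C | intermediate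
16 | phloroglucinol | Oc1cc(O)cc(O)c1 | starting material
17 | 3,5-bis(allyloxy)phenol | C=CCOc1cc(O)cc(OCC=C)c1 | intermediate
18 | methyl (2Z)-3-{4-(allyloxy)-3-[(2R)-2-[(tert-butyldimethylsilyl)oxy]-3-methylbut-3-en-1-yl]phenyl}-3-[3,5-bis(allyloxy)phenoxy]prop-2-enoate | C=C(C)[C@H](O[Si](C)(C)C(C)(C)C)Cc1cc(/C(Oc2cc(OCC=C)cc(OCC=C)c2)=C/C(=O)OC)ccc1OCC=C | intermediate
19 | (2Z)-3-{4-(allyloxy)-3-[(2R)-2-[(tert-butyldimethylsilyl)oxy]-3-methylbut-3-en-1-yl]phenyl}-3-[3,5-bis(allyloxy)phenoxy]prop-2-enoic acid | C=C(C)[C@H](O[Si](C)(C)C(C)(C)C)Cc1cc(/C(Oc2cc(OCC=C)cc(OCC=C)c2)=C/C(=O)O)ccc1OCC=C | intermediate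
20 | (2Z)-3-{4-(allyloxy)-3-[(2R)-2-[(tert-butyldimethylsilyl)oxy]-3-methylbut-3-en-1-yl]phenyl}-3-[3,5-bis(allyloxy)phenoxy]prop-2-enoyl chloride | C=C(C)[C@H](O[Si](C)(C)C(C)(C)C)Cc1cc(/C(Oc2cc(OCC=C)cc(OCC=C)c2)=C/C(=O)Cl)ccc1OCC=C | intermediate
21 | 5,7-bis(allyloxy)-2-{4-(allyloxy)-3-[(2R)-2-[(tert-butyldimethylsilyl)oxy]-3-methylbut-3-en-1-yl]phenyl}-4H-chromen-4-one | C=C(C)[C@H](O[Si](C)(C)C(C)(C)C)Cc1cc(-c2cc(=O)c3c(OCC=C)cc(OCC=C)cc3o2)ccc1OCC=C | intermediate
22 | 2-{3-[(2R)-2-[(tert-butyldimethylsilyl)oxy]-3-methylbut-3-en-1-yl]-4-hydroxyphenyl}-5,7-dihydroxy-4H-chromen-4-one | C=C(C)[C@H](O[Si](C)(C)C(C)(C)C)Cc1cc(-c2cc(=O)c3c(O)cc(O)cc3o2)ccc1O | intermediate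
23 | 5,7-dihydroxy-2-{4-hydroxy-3-[(2R)-2-hydroxy-3-methylbut-3-en-1-yl]phenyl}-4H-chromen-4-one (CNP0184617.1) | C=C(C)[C@H](O)Cc1cc(-c2cc(=O)c3c(O)cc(O)cc3o2)ccc1O | target

**Count and risks**

Total step count: 14. Longest linear sequence: 13 steps (steps 1–8 and 10–14, from 1 to 23); step 9 is the only step of the second branch.

Steps most likely to fail:

Step 12. Ionisation of the acid chloride under the buffered zinc conditions may be too slow, so that hydrolysis back to the acid or intermolecular acylation takes over, or the Lewis acid may strip the silyl ether or the peri allyl ether. The fallback closes ring C at oxygen instead; it sets out from 17 and 13 and comes back at 21. Magnesium-mediated ortho-formylation of 17 (MgCl2, Et3N, paraformaldehyde, MeCN, reflux) should give 2-hydroxy-4,6-bis(allyloxy)benzaldehyde F1, the two ortho positions of 17 being equivalent. F1 is converted to its lithium phenoxide with LiN(SiMe3)2 and treated with lithium acetylide 14 (from 13 and n-BuLi, THF, −78 → 0 °C) to give the ring A/ring B propargylic alcohol F2 as both carbinol epimers. MnO2 in CH2Cl2 should oxidise it to the 2-hydroxyaryl ynone F3, which removes the extra centre. Et2NH in EtOH at reflux then turns F3, through its enaminone, into 21 by 6-endo oxa-Michael closure with loss of the amine, the established flavone synthesis from o-hydroxyaryl alkynyl ketones.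

Step 10. Addition to the donor-substituted β-aryl alkynoate may stall, or the ambident phenoxide may attack through carbon. The fallback makes the C–O bond by vinylic substitution; it sets out from 15 and comes back at 18. Anti hydroiodination of 15 (LiI, AcOH, MeCN, 70 °C) should give the (Z)-β-iodocinnamate F4. Ullmann-type coupling of F4 with 17 (CuI, N,N-dimethylglycine, Cs2CO3, dioxane, 60 °C) should then form the aryl vinyl ether with retention of alkene geometry; addition–elimination at the β-carbon leads to the same product.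

Step 2. The arylmagnesium may attack the ester carbonyl instead of the epoxide carbon, or halide may open the epoxide. The fallback builds the side chain from a prenyl group with reagent-controlled oxygenation; it sets out from 3 (through the same arylmagnesium 5) and comes back at 10. Reaction of 5 with prenyl bromide (THF, −20 → 0 °C, no copper, so that attack at the primary carbon prevails) should give the prenylarene F5. Shi epoxidation (D-fructose-derived ketone, KHSO5, K2CO3 buffer, MeCN/dimethoxymethane/H2O, 0 °C) oxidises only the trisubstituted alkene and is expected from the spiro transition-state model to give the (R)-epoxide F6; the enantiomeric ketone is available should the sense prove opposite. Diethylaluminium 2,2,6,6-tetramethylpiperidide (Et2Al–NC9H18, toluene, 0 °C) should cleave the tertiary C–O bond with loss of a methyl proton and give the (R)-allylic alcohol F7, the secondary C–O bond staying intact. TBSCl and imidazole in DMF then return to 10.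

Further compounds
F1 | step 12 | 2-hydroxy-4,6-bis(allyloxy)benzaldehyde | O=Cc1c(O)cc(OCC=C)cc1OCC=C
F2 | step 12 | 1-[2-hydroxy-4,6-bis(allyloxy)phenyl]-3-{4-(allyloxy)-3-[(2R)-2-[(tert-butyldimethylsilyl)oxy]-3-methylbut-3-en-1-yl]phenyl}prop-2-yn-1-ol (both carbinol epimers) | C=C(C)[C@H](O[Si](C)(C)C(C)(C)C)Cc1cc(C#CC(O)c2c(O)cc(OCC=C)cc2OCC=C)ccc1OCC=C
F3 | step 12 | 1-[2-hydroxy-4,6-bis(allyloxy)phenyl]-3-{4-(allyloxy)-3-[(2R)-2-[(tert-butyldimethylsilyl)oxy]-3-methylbut-3-en-1-yl]phenyl}prop-2-yn-1-one | C=C(C)[C@H](O[Si](C)(C)C(C)(C)C)Cc1cc(C#CC(=O)c2c(O)cc(OCC=C)cc2OCC=C)ccc1OCC=C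
F4 | step 10 | methyl (2Z)-3-{4-(allyloxy)-3-[(2R)-2-[(tert-butyldimethylsilyl)oxy]-3-methylbut-3-en-1-yl]phenyl}-3-iodoprop-2-enoate | C=C(C)[C@H](O[Si](C)(C)C(C)(C)C)Cc1cc(/C(I)=C/C(=O)OC)ccc1OCC=C
F5 | step 2 | 1-(allyloxy)-4-bromo-2-(3-methylbut-2-en-1-yl)benzene | CC(C)=CCc1cc(Br)ccc1OCC=C
F6 | step 2 | (3R)-3-[2-(allyloxy)-5-bromobenzyl]-2,2-dimethyloxirane | CC1(C)O[C@@H]1Cc1cc(Br)ccc1OCC=C
F7 | step 2 | (2R)-1-[2-(allyloxy)-5-bromophenyl]-3-methylbut-3-en-2-ol | C=C(C)[C@H](O)Cc1cc(Br)ccc1OCC=C
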